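**Retrosynthetic overview**
1. Target 14 ⇐ acetylation of the tertiary alcohol 12, done last because the β-acetoxy ketone is base-sensitive.
2. 12 ⇐ C5–C bond: α′-allylation of the polyanion of hydroxy-enone acid 8 with (Z)-1-bromopent-2-ene 10 (from (Z)-pent-2-en-1-ol 9).
3. 8 ⇐ triol 6 by oxidation (allylic CHOH → enone, CH2OH → CO2H); 6 ⇐ bis-silyl ether 5.
4. 5 ⇐ C4–chain bond: anti-selective 1,2-addition of the C8 organocerium (from bromide 2) to (S)-4-silyloxycyclopentenone 1; the silyloxy centre relays chirality to the quaternary carbinol and is then oxidised away.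
5. Rings: the only ring (the cyclopentenone) is bought intact in 1; no ring-forming step.

Assumption: CIP analysis of the given SMILES gives (1S,5S) for the cyclopentenyl unit, meaning OAc is cis to the pentenyl group and the two carbon chains are trans; 1 and 2 are taken as catalogue compounds.

**Step 1**
Reactants: 1 (4S)-4-[(tert-butyldimethylsilyl)oxy]cyclopent-2-en-1-one; 2 (8-bromooctyloxy)(tert-butyl)dimethylsilane
Product: 5 (1R,4S)-4-[(tert-butyldimethylsilyl)oxy]-1-{8-[(tert-butyldimethylsilyl)oxy]octyl}cyclopent-2-en-1-ol, via Grignard reagent 3 (not isolated), via organocerium reagent 4 (not isolated)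
Conditions: Mg, I2 (cat.), THF, 40 °C; anhydrous CeCl3 (1.5 equiv), THF, −78 °C, 1 h; then 1, −78 °C; pH 7 aqueous quench; chromatography
Reagents that add atoms: none
Why: Grignard formation followed by Imamoto organocerium 1,2-addition, in which the non-basic RCeCl2 attacks the enone carbonyl without enolisation or β-elimination of the silyloxy group and enters anti to the OTBS group, so the existing (S)-carbinol sets the new quaternary carbinol as R (cis-1,4-dioxygenated cyclopentene).

**Step 2**
Reactants: 5 (1R,4S)-4-[(tert-butyldimethylsilyl)oxy]-1-{8-[(tert-butyldimethylsilyl)oxy]octyl}cyclopent-2-en-1-ol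
Product: 6 (1R,4S)-1-(8-hydroxyoctyl)cyclopent-2-ene-1,4-diol
Conditions: TBAF (2.5 equiv), THF, 0 °C → rt
Reagents that add atoms: none
Why: Fluoride-driven cleavage of both Si–O bonds (global desilylation) under non-acidic conditions spares the acid-sensitive tertiary allylic alcohol and touches no stereocentre.

**Step 3**
Reactants: 6 (1R,4S)-1-(8-hydroxyoctyl)cyclopent-2-ene-1,4-diol
Product: 8 8-[(1R)-1-hydroxy-4-oxocyclopent-2-en-1-yl]octanoic acid, via keto aldehyde 7 (not isolated)
Conditions: TEMPO (0.2 equiv), PhI(OAc)2 (2.5 equiv), MeCN/CH2Cl2, rt; then NaClO2, NaH2PO4, 2-methylbut-2-ene, t-BuOH/H2O, 0 °C → rt (one pot)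
Reagents that add atoms: sodium chlorite, [Na+].[O-]Cl=O
Why: TEMPO/PhI(OAc)2 oxidation takes the allylic secondary carbinol to the enone and the primary carbinol to the aldehyde, and Pinnick oxidation then gives the acid, while the tertiary alcohol cannot be oxidised, so the relay stereocentre is destroyed and the quaternary centre is kept.

**Step 4**
Reactants: 9 (2Z)-pent-2-en-1-ol
Product: 10 (2Z)-1-bromopent-2-ene
Conditions: PBr3 (0.4 equiv), pyridine (cat.), Et2O, −20 → 0 °C; used fresh
Reagents that add atoms: phosphorus tribromide, BrP(Br)Br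
Why: SN2 displacement of the phosphite ester of a primary allylic alcohol by bromide at low temperature keeps the Z geometry and avoids allylic transposition.

**Step 5**
Reactants: 8 8-[(1R)-1-hydroxy-4-oxocyclopent-2-en-1-yl]octanoic acid; 10 (2Z)-1-bromopent-2-ene
Product: 12 8-[(1S,5S)-1-hydroxy-4-oxo-5-[(2Z)-pent-2-en-1-yl]cyclopent-2-en-1-yl]octanoic acid, via trilithium salt 11 (not isolated)
Conditions: LDA (3.3 equiv), THF/DMPU (9:1), −78 °C, 1 h; then 10 (1.2 equiv), −78 → −40 °C; AcOH quench at −78 °C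
Reagents that add atoms: none
Why: Kinetic α′-deprotonation gives the carboxylate/alkoxide/cross-conjugated dienolate (β-elimination and retro-aldol are blocked because the β-oxygen is an alkoxide and the carbonyl is masked as enolate), and SN2 C-allylation is expected on the face anti to the C4 alkyl chain (syn to the small O–Li), giving the trans-dialkyl 5S centre, which should also be the thermodynamically preferred C5 epimer.

**Step 6**
Reactants: 12 8-[(1S,5S)-1-hydroxy-4-oxo-5-[(2Z)-pent-2-en-1-yl]cyclopent-2-en-1-yl]octanoic acid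
Product: 14 8-[(1S,5S)-1-acetoxy-4-oxo-5-[(2Z)-pent-2-en-1-yl]cyclopent-2-en-1-yl]octanoic acid, via mixed anhydride 13 (not isolated)
Conditions: Ac2O (3 equiv), Sc(OTf)3 (2 mol%), MeCN, −20 °C; then THF/H2O, rt
Reagents that add atoms: acetic anhydride, CC(=O)OC(C)=O
Why: Lewis-acid-catalysed acetylation of the hindered tertiary alcohol under base-free conditions avoids E1cB loss of the β-acetoxy group; the carboxyl group is transiently tied up as the mixed anhydride and released on aqueous work-up, and no stereocentre is touched.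

**Compound list**
1 | (4S)-4-[(tert-butyldimethylsilyl)oxy]cyclopent-2-en-1-one | O=C1C=C[C@@H](O[Si](C)(C)C(C)(C)C)C1 | starting material
2 | (8-bromooctyloxy)(tert-butyl)dimethylsilane | CC(C)(C)[Si](C)(C)OCCCCCCCCBr | starting material
3 | {8-[(tert-butyldimethylsilyl)oxy]octyl}magnesium bromide (Grignard reagent) | CC(C)(C)[Si](C)(C)OCCCCCCCC[Mg]Br | intermediate (not isolated)
4 | dichloro{8-[(tert-butyldimethylsilyl)oxy]octyl}cerium (organocerium reagent) | CC(C)(C)[Si](C)(C)OCCCCCCCC[Ce](Cl)Cl | intermediate (not isolated)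
5 | (1R,4S)-4-[(tert-butyldimethylsilyl)oxy]-1-{8-[(tert-butyldimethylsilyl)oxy]octyl}cyclopent-2-en-1-ol | CC(C)(C)[Si](C)(C)OCCCCCCCC[C@]1(O)C=C[C@@H](O[Si](C)(C)C(C)(C)C)C1 | intermediate
6 | (1R,4S)-1-(8-hydroxyoctyl)cyclopent-2-ene-1,4-diol | OCCCCCCCC[C@]1(O)C=C[C@@H](O)C1 | intermediate
7 | 8-[(1R)-1-hydroxy-4-oxocyclopent-2-en-1-yl]octanal (keto aldehyde) | O=CCCCCCCC[C@]1(O)C=CC(=O)C1 | intermediate (not isolated)
8 | 8-[(1R)-1-hydroxy-4-oxocyclopent-2-en-1-yl]octanoic acid | OC(=O)CCCCCCC[C@]1(O)C=CC(=O)C1 | intermediate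
9 | (2Z)-pent-2-en-1-ol | CC/C=C\CO | starting material
10 | (2Z)-1-bromopent-2-ene | CC/C=C\CBr | intermediate
11 | trilithium carboxylate/alkoxide/dienolate of 8 (trilithium salt) | [Li]OC(=O)CCCCCCC[C@]1(O[Li])C=CC(O[Li])=C1 | intermediate (not isolated)
12 | 8-[(1S,5S)-1-hydroxy-4-oxo-5-[(2Z)-pent-2-en-1-yl]cyclopent-2-en-1-yl]octanoic acid | CC/C=C\C[C@@H]1C(=O)C=C[C@]1(CCCCCCCC(=O)O)O | intermediate
13 | acetic 8-[(1S,5S)-1-acetoxy-4-oxo-5-[(2Z)-pent-2-en-1-yl]cyclopent-2-en-1-yl]octanoic anhydride (mixed anhydride) | CC/C=C\C[C@@H]1C(=O)C=C[C@]1(CCCCCCCC(=O)OC(C)=O)OC(C)=O | intermediate (not isolated)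
14 | 8-[(1S,5S)-1-acetoxy-4-oxo-5-[(2Z)-pent-2-en-1-yl]cyclopent-2-en-1-yl]octanoic acid (CNP0348716.1) | CC/C=C\C[C@@H]1C(=O)C=C[C@]1(CCCCCCCC(=O)O)OC(C)=O | target

**Totals**
Total step count: 6. Longest linear sequence: 5 steps (1 → 5 → 6 → 8 → 12 → 14; step 4 is a one-step side branch).

**Three steps most likely to fail**

Step 5 (allylation of a trilithio species). The risks are poor solubility and aggregation of the trianion, competing O-alkylation of the carboxylate, and uncertain facial selectivity at C5. The fallback removes the carboxylate from the anion. It sets out from 8 and comes back at 12. Acid 8 is esterified with TMSCHN2 (PhMe/MeOH, 0 °C) to methyl 8-[(1R)-1-hydroxy-4-oxocyclopent-2-en-1-yl]octanoate F1. F1 is deprotonated with only 2.2 equiv LDA (THF/DMPU, −78 °C) to its dilithium alkoxide/dienolate salt F2. F2 is allylated with 10 to methyl 8-[(1S,5S)-1-hydroxy-4-oxo-5-[(2Z)-pent-2-en-1-yl]cyclopent-2-en-1-yl]octanoate F3. The methyl ester is then cleaved with pig-liver esterase (pH 7 phosphate buffer/acetone, rt), which leaves the β-hydroxy ketone alone, to return to 12.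

Step 6 (acetylation of a hindered tertiary β-hydroxy ketone beside a free acid). The risks are incomplete conversion, Lewis-acid-induced retro-aldol, and complications from the anhydride. The fallback switches to carboxyl protection plus nucleophilic catalysis. It sets out from 12 and comes back at 14. The carboxyl group of 12 is silylated selectively (TBSCl 1.05 equiv, imidazole, CH2Cl2, 0 °C; the tertiary OH does not react) to tert-butyldimethylsilyl 8-[(1S,5S)-1-hydroxy-4-oxo-5-[(2Z)-pent-2-en-1-yl]cyclopent-2-en-1-yl]octanoate F4. F4 is acetylated with Ac2O, DMAP (cat.) and pyridine (0 °C → rt) to tert-butyldimethylsilyl 8-[(1S,5S)-1-acetoxy-4-oxo-5-[(2Z)-pent-2-en-1-yl]cyclopent-2-en-1-yl]octanoate F5. The labile silyl ester is hydrolysed in the work-up (AcOH/THF/H2O, rt) to give 14.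

Step 3 (two carbinols taken to two different oxidation levels in one pot beside a tertiary allylic alcohol). The risks are sluggish oxidation of the secondary carbinol and oxoammonium-induced allylic transposition. The fallback replaces the global oxidation by a site-selective, stepwise one. It sets out from 6 and comes back at 8. Activated MnO2 (acetone/CH2Cl2, rt) oxidises only the allylic carbinol of 6 to (4R)-4-hydroxy-4-(8-hydroxyoctyl)cyclopent-2-en-1-one F6, which is isolated. The primary alcohol is then taken to the acid with catalytic TEMPO/NaOCl and stoichiometric NaClO2 (MeCN, pH 6.7 phosphate buffer, 35 °C; aldehyde 7 is again the transient intermediate) to give 8.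

**Further compounds**
F1 | step 5 | methyl 8-[(1R)-1-hydroxy-4-oxocyclopent-2-en-1-yl]octanoate | COC(=O)CCCCCCC[C@]1(O)C=CC(=O)C1
F2 | step 5 | dilithium alkoxide/dienolate salt of F1 | COC(=O)CCCCCCC[C@]1(O[Li])C=CC(O[Li])=C1
F3 | step 5 | methyl 8-[(1S,5S)-1-hydroxy-4-oxo-5-[(2Z)-pent-2-en-1-yl]cyclopent-2-en-1-yl]octanoate | CC/C=C\C[C@@H]1C(=O)C=C[C@]1(CCCCCCCC(=O)OC)O
F4 | step 6 | tert-butyldimethylsilyl 8-[(1S,5S)-1-hydroxy-4-oxo-5-[(2Z)-pent-2-en-1-yl]cyclopent-2-en-1-yl]octanoate | CC/C=C\C[C@@H]1C(=O)C=C[C@]1(CCCCCCCC(=O)O[Si](C)(C)C(C)(C)C)O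
F5 | step 6 | tert-butyldimethylsilyl 8-[(1S,5S)-1-acetoxy-4-oxo-5-[(2Z)-pent-2-en-1-yl]cyclopent-2-en-1-yl]octanoate | CC/C=C\C[C@@H]1C(=O)C=C[C@]1(CCCCCCCC(=O)O[Si](C)(C)C(C)(C)C)OC(C)=O
F6 | step 3 | (4R)-4-hydroxy-4-(8-hydroxyoctyl)cyclopent-2-en-1-one | OCCCCCCCC[C@]1(O)C=CC(=O)C1
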